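The earlier runs and the new flask are calculated with made-up constants; noise was put on by code.

Choose between north and west with one time constant and leave the concentrations aside: the time in which a flask's rate falls by a factor e.

| flask | starting material | coupling partner | free catalyst | impurity | temperature | remark | time |
|---|---|---|---|---|---|---|---|
| larch | 0.050 M | 0.045 M | 0.60 mM | 0.12 mM | 105 °C | run made earlier |  |
| maple | 0.050 M | 0.045 M | 0.60 mM | 0.27 mM | 118 °C | run made earlier |  |
| cedar | 0.050 M | 0.022 M | 0.60 mM | 0.18 mM | 105 °C | run made earlier |  |
| north | 0.050 M | 0.0450 M | 0.60 mM | 0.18 mM | 125 °C |  | 80 min |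
| west | 0.050 M | 0.0450 M | 0.60 mM | 0.18 mM | 110 °C |  | 80 min |

- larch (time / min: target / %, starting material / %): 15.0: 3.7, 96.6; 50.0: 10.2, 88.5; 80.0: 17.9, 79.6; 150: 33.5, 66.6; 240: 48.0, 50.1
- maple (time / min: target / %, starting material / %): 8.00: 3.3, 97.1; 12.0: 4.9, 95.6; 20.0: 6.0, 93.1; 40.0: 12.1, 86.0; 60.0: 18.1, 81.7; 90.0: 26.3, 73.1
- cedar (time / min: target / %, starting material / %): 50.0: 6.8, 92.4; 120: 20.3, 79.5; 150: 23.1, 76.0; 240: 31.2, 68.2

(readings scatter by 1 percentage point)

* the flask that comes out highest in amount of target, in percent of the starting material charged, or "all alike" when all lie within 1.5 percentage points (north / west / all alike)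
* target at the end, in percent of the starting material charged, north
* target at the end, in percent of the starting material charged, west

- a reading or a percentage of target counts all its forms, free or not

My own reckoning starts in the larch run, whose starting material reads as a lifetime of 351 min at 80.0 min and 347 min at 240 min, so larch looks pseudo-first-order, its rate shrinking with the starting material that remains, and any slowing from the coupling partner rides inside that number, since north and west carry the larch charges of both.

The maple run reads 287 min, but it changes impurity and temperature together, so I assume that each impurity removes one free catalyst, which makes the starting [free catalyst] less the starting [impurity], my working catalyst, 0.480 mM in larch, 0.330 mM in maple and 0.420 mM in north and west. Per working catalyst, the maple reading then comes out 1.76 times faster than larch, and stretching that factor exponentially over the degrees speeds north by a factor of 2.38 over larch and west by a factor of 1.24, while their smaller working catalyst multiplies both rates by 0.875.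

North's lifetime of starting material 167 min is therefore shorter than west's 319 min. On these lifetimes I reckon the rate at 80 min at 0.619 of its start in north and 0.778 in west. Since target plus starting material read 98.1% at the end of larch, I expect 38.1% target in north and 22.2% in west.

The forecast names north too, with 37% for north and 20% for west, both below mine, and it shades north down because “Maple's early fade hints at catalyst decay when hot”.

The flasks give 36.8% in north and 21.5% in west, so north comes out highest.

    coupling partner + free catalyst → catalyst intermediate A (k = 48.0 M⁻¹ min⁻¹, Ea = 81.0 kJ mol⁻¹)
    catalyst intermediate A ⇌ catalyst intermediate B (K = 5.70, k = 2.70 min⁻¹, Ea = 112 kJ mol⁻¹, ΔH = −9.00 kJ mol⁻¹)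
    starting material + catalyst intermediate B ⇌ catalyst intermediate C (K = 17.0 M⁻¹, k = 2400 M⁻¹ min⁻¹, Ea = 42.0 kJ mol⁻¹, ΔH = −90.0 kJ mol⁻¹)
    catalyst intermediate C → free catalyst + target (k = 1.20 min⁻¹, Ea = 107 kJ mol⁻¹)
    coupling partner + target ⇌ idle adduct, settled at all times (K = 37.0 M⁻¹, ΔH = −4.00 kJ mol⁻¹)
    target → over-reaction product (k = 3.30 × 10⁻⁵ min⁻¹, Ea = 129 kJ mol⁻¹)
    free catalyst + impurity → spent catalyst (k = 37000 M⁻¹ min⁻¹, Ea = 50.0 kJ mol⁻¹)
    (constants at 110 °C)

The lifetime of 167 min leaves 61.9% of the starting material in north at 80.0 min, and north holds 62.9%. What that number does not show is that 14.7% of the starting material charged stands in north as idle adduct, counted in the target, while over-reaction product stands at 0.126% and its step makes no difference to north's target. Left until 5.0 h, north has run 1.80 lifetimes, which leaves 16.6% of the starting material; that neighbour holds 19.2% of it, with target at 78.9%.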